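**Strategy.** The route rests on closing the oxane (locants: O1, C2 enyne arm, C3–Cl, C4, C5–Br, C6 bromopentenyl arm) through the C4–C5 bond. The feature exploited is the syn-1,3-diaxial C3(Cl)–C4H2–C5(X) triad next to O1. An acyclic α-alkoxy aldehyde (C5, C6) carrying a vinyl group (C3=C4) on C2 undergoes a TiCl4-mediated Prins cyclisation in which C4 attacks the O1-chelated aldehyde and titanium hands chloride to C3, so the ring, the C3 chloride and the C5 carbinol arise in one operation. The precursor comes from one resolved allylic alcohol and a glycolate alkylation; C5–OH then becomes bromide with net retention.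

Key step: step 12

Remark on locants: ring compounds carry the locants of the target oxane (O1; C2 bears the pentenynyl arm or its precursor; C3 chlorine; C4 methylene; C5 oxygen or bromine; C6 the bromopentenyl arm).
Assumption: 3-[(tert-butyldiphenylsilyl)oxy]propanal (6) is taken as a purchased material; otherwise it is two steps from propane-1,3-diol.

**Bromopentenyl arm**

Step 1
Reactants: 1 but-1-yne
Product: 2 (E)-2-bromo-1-iodobut-1-ene
Conditions: IBr (1.0 equiv), CH2Cl2, −78 to 0 °C, dark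
Reagents that add atoms: iodine monobromide, BrI
Why: Electrophilic anti addition of iodine monobromide to a terminal alkyne (iodine to the terminal carbon, bromide to the internal one) should give the E dihaloalkene, which fixes the cis relation of the ethyl group and the future CH2 arm.

Step 2
Reactants: 2 (E)-2-bromo-1-iodobut-1-ene
Product: 3 methyl (2E)-3-bromopent-2-enoate
Conditions: CO (1 atm), MeOH, Et3N, PdCl2(PPh3)2 (3 mol%), DMF, 25 °C
Reagents that add atoms: carbon monoxide, [C-]#[O+]; methanol, CO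
Why: Palladium-catalysed alkoxycarbonylation of a vinyl iodide should occur only at the C–I bond and with retention of olefin geometry, the vinyl bromide being far slower in oxidative addition.

Step 3
Reactants: 3 methyl (2E)-3-bromopent-2-enoate
Product: 4 (2E)-3-bromopent-2-en-1-ol
Conditions: i-Bu2AlH (2.2 equiv), CH2Cl2, −78 °C; then aq. potassium sodium tartrate
Reagents that add atoms: none
Why: Aluminium hydride 1,2-reduction of an enoate at low temperature should give the allylic alcohol and leave the vinyl bromide and the olefin geometry untouched.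

Step 4
Reactants: 4 (2E)-3-bromopent-2-en-1-ol
Product: 5 (2E)-3-bromo-1-iodopent-2-ene
Conditions: I2, PPh3, imidazole, CH2Cl2, 0 °C, dark; used at once
Reagents that add atoms: iodine, II
Why: Appel-type iodination of a primary allylic alcohol by SN2 displacement should give the reactive allylic iodide without allylic transposition.

**Main line**

Step 5
Reactants: 6 3-[(tert-butyldiphenylsilyl)oxy]propanal
Product: 7 rac-5-[(tert-butyldiphenylsilyl)oxy]pent-1-en-3-ol
Conditions: CH2=CHMgBr, THF, −78 to 0 °C; then H2O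
Reagents that add atoms: vinylmagnesium bromide, C=C[Mg]Br
Why: Grignard addition of a vinyl nucleophile to the aldehyde gives the racemic secondary allylic alcohol.

Step 6
Reactants: 7 rac-5-[(tert-butyldiphenylsilyl)oxy]pent-1-en-3-ol
Product: 8 (3S)-5-[(tert-butyldiphenylsilyl)oxy]pent-1-en-3-ol
Conditions: Ti(OiPr)4 (0.2 equiv), D-(−)-diisopropyl tartrate (0.24 equiv), t-BuOOH (0.6 equiv), 4 Å molecular sieves, CH2Cl2, −20 °C
Reagents that add atoms: none
Why: Sharpless kinetic resolution: with the D-(−)-tartrate titanium catalyst the R enantiomer is epoxidised much faster, so the S allylic alcohol (the future C2 stereocentre) should be recovered in high enantiomeric purity.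

Step 7
Reactants: 8 (3S)-5-[(tert-butyldiphenylsilyl)oxy]pent-1-en-3-ol
Product: 9 2-{[(3S)-5-[(tert-butyldiphenylsilyl)oxy]pent-1-en-3-yl]oxy}acetic acid
Conditions: BrCH2CO2H, NaH (3 equiv), THF, 0 °C to rt; then aq. HCl
Reagents that add atoms: bromoacetic acid, OC(=O)CBr
Why: Williamson etherification of the sodium alkoxide with sodium bromoacetate should give the glycolic acid ether without touching the C2 stereocentre.

Step 8
Reactants: 9 2-{[(3S)-5-[(tert-butyldiphenylsilyl)oxy]pent-1-en-3-yl]oxy}acetic acid; 10 (4S)-4-benzyl-1,3-oxazolidin-2-one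
Product: 12 (4S)-4-benzyl-3-(2-{[(3S)-5-[(tert-butyldiphenylsilyl)oxy]pent-1-en-3-yl]oxy}acetyl)-1,3-oxazolidin-2-one, via mixed pivalic anhydride 11 (not isolated)
Conditions: t-BuCOCl, Et3N, THF, −20 °C; then 10, LiCl, rt
Reagents that add atoms: none
Why: N-acylation of the oxazolidinone through the mixed pivalic anhydride (LiCl/Et3N activation) installs the Evans-type auxiliary for the next step.

Step 9
Reactants: 12 (4S)-4-benzyl-3-(2-{[(3S)-5-[(tert-butyldiphenylsilyl)oxy]pent-1-en-3-yl]oxy}acetyl)-1,3-oxazolidin-2-one; 5 (2E)-3-bromo-1-iodopent-2-ene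
Product: 14 (4S)-4-benzyl-3-[(2R,4E)-5-bromo-2-{[(3S)-5-[(tert-butyldiphenylsilyl)oxy]pent-1-en-3-yl]oxy}hept-4-enoyl]-1,3-oxazolidin-2-one, via sodium enolate 13 (not isolated)
Conditions: NaN(SiMe3)2, THF, −78 °C; then 5, −78 to −45 °C
Reagents that add atoms: none
Why: Evans-type glycolate alkylation: the chelated Z sodium enolate is alkylated by the allylic iodide on the face anti to the benzyl group, which should set C6 as R (cis to the C2 arm after ring closure), and the low temperature keeps the [2,3]-Wittig shift of the allyloxy enolate from competing.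

Step 10
Reactants: 14 (4S)-4-benzyl-3-[(2R,4E)-5-bromo-2-{[(3S)-5-[(tert-butyldiphenylsilyl)oxy]pent-1-en-3-yl]oxy}hept-4-enoyl]-1,3-oxazolidin-2-one
Product: 15 (2R,4E)-5-bromo-2-{[(3S)-5-[(tert-butyldiphenylsilyl)oxy]pent-1-en-3-yl]oxy}hept-4-en-1-ol
Conditions: LiBH4, MeOH (1 equiv), Et2O, 0 °C
Reagents that add atoms: none
Why: Reductive cleavage of the N-acyl oxazolidinone with LiBH4 gives the primary alcohol and returns the auxiliary without epimerising C6.

Step 11
Reactants: 15 (2R,4E)-5-bromo-2-{[(3S)-5-[(tert-butyldiphenylsilyl)oxy]pent-1-en-3-yl]oxy}hept-4-en-1-ol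
Product: 16 (2R,4E)-5-bromo-2-{[(3S)-5-[(tert-butyldiphenylsilyl)oxy]pent-1-en-3-yl]oxy}hept-4-enal
Conditions: Dess–Martin periodinane, NaHCO3, CH2Cl2, 0 °C to rt; used at once
Reagents that add atoms: none
Why: Buffered Dess–Martin oxidation should give the α-alkoxy aldehyde without epimerisation at C6.

Step 12
Reactants: 16 (2R,4E)-5-bromo-2-{[(3S)-5-[(tert-butyldiphenylsilyl)oxy]pent-1-en-3-yl]oxy}hept-4-enal
Product: 17 (2S,3S,5R,6R)-6-[(2E)-3-bromopent-2-en-1-yl]-2-{2-[(tert-butyldiphenylsilyl)oxy]ethyl}-3-chlorooxan-5-ol (target locants; all four ring substituents cis)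
Conditions: TiCl4 (1.5 equiv), CH2Cl2, −78 °C; then aq. NaHCO3
Reagents that add atoms: titanium tetrachloride, Cl[Ti](Cl)(Cl)Cl
Why: TiCl4 binds the aldehyde oxygen and the ether oxygen O1 in a five-membered chelate, and the terminal carbon C4 of the C2 vinyl group attacks the activated carbonyl carbon C5 (Prins-type carbonyl–olefin addition) through a chair with both arms equatorial, while the positive charge developing at C3 is quenched by a chloride handed over from the same titanium centre (syn addition across C3=C4). The closest known reaction type is the Lewis acid-mediated cyclisation of hex-5-enal-type aldehydes to cis-3-chlorocyclohexanols with chloride transfer from the metal alkoxide, combined with chelate-controlled addition to α-alkoxy aldehydes. The oxane closes in a 6-endo-trig mode with respect to the olefin (exo with respect to the carbonyl group). C5 is set by the chelate (attack anti to the C6 arm, oxygen axial and gauche to O1) and C3 by the intramolecular chloride delivery, which can reach only the axial position on the face of the C5–O–Ti unit, while C2 and C6 are carried in unchanged. The step needs attack by C4 and not C3 (secondary against primary cation secures this), needs the distant and halogen-deactivated bromoalkene to stay out (only four-membered or 5-endo closures are open to it), and needs cyclisation to outrun ionisation of the allylic C2–O1 bond, which the low temperature and the intramolecularity are meant to secure.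

Step 13
Reactants: 17 (2S,3S,5R,6R)-6-[(2E)-3-bromopent-2-en-1-yl]-2-{2-[(tert-butyldiphenylsilyl)oxy]ethyl}-3-chlorooxan-5-ol
Product: 18 (2S,3S,5S,6R)-6-[(2E)-3-bromopent-2-en-1-yl]-2-{2-[(tert-butyldiphenylsilyl)oxy]ethyl}-3-chlorooxan-5-yl 4-nitrobenzoate
Conditions: 4-O2NC6H4CO2H, PPh3, i-PrO2CN=NCO2i-Pr, toluene, 0 °C to rt
Reagents that add atoms: 4-nitrobenzoic acid, OC(=O)c1ccc(cc1)[N+](=O)[O-]
Why: Mitsunobu reaction: the carboxylate displaces the axial oxyphosphonium group at C5 from the unhindered equatorial side, so C5 should be inverted to the equatorial ester.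

Step 14
Reactants: 18 (2S,3S,5S,6R)-6-[(2E)-3-bromopent-2-en-1-yl]-2-{2-[(tert-butyldiphenylsilyl)oxy]ethyl}-3-chlorooxan-5-yl 4-nitrobenzoate
Product: 19 (2S,3S,5S,6R)-6-[(2E)-3-bromopent-2-en-1-yl]-2-{2-[(tert-butyldiphenylsilyl)oxy]ethyl}-3-chlorooxan-5-ol (C5 hydroxyl trans to the other three substituents)
Conditions: K2CO3 (cat.), MeOH, 0 °C to rt
Reagents that add atoms: none
Why: Base-catalysed methanolysis (transesterification) of the activated nitrobenzoate frees the equatorial C5 alcohol without touching the halides.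

Step 15
Reactants: 19 (2S,3S,5S,6R)-6-[(2E)-3-bromopent-2-en-1-yl]-2-{2-[(tert-butyldiphenylsilyl)oxy]ethyl}-3-chlorooxan-5-ol
Product: 20 (2S,3S,5R,6R)-5-bromo-6-[(2E)-3-bromopent-2-en-1-yl]-2-{2-[(tert-butyldiphenylsilyl)oxy]ethyl}-3-chlorooxane (all-cis)
Conditions: CBr4, P(n-C8H17)3, toluene, 60 °C
Reagents that add atoms: carbon tetrabromide, BrC(Br)(Br)Br
Why: Appel-type bromination: bromide attacks the equatorial alkoxyphosphonium at C5 by SN2 from the axial side, which should invert C5 to the axial bromide syn to chlorine, the equatorial leaving group having no anti-periplanar hydrogen for E2.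

Step 16
Reactants: 20 (2S,3S,5R,6R)-5-bromo-6-[(2E)-3-bromopent-2-en-1-yl]-2-{2-[(tert-butyldiphenylsilyl)oxy]ethyl}-3-chlorooxane
Product: 21 2-[(2S,3S,5R,6R)-5-bromo-6-[(2E)-3-bromopent-2-en-1-yl]-3-chlorooxan-2-yl]ethan-1-ol
Conditions: HF·pyridine, pyridine, THF, 0 °C to rt
Reagents that add atoms: none
Why: Fluoride-mediated desilylation under mildly acidic conditions removes the silyl ether without base-induced elimination of the secondary halides.

Step 17
Reactants: 21 2-[(2S,3S,5R,6R)-5-bromo-6-[(2E)-3-bromopent-2-en-1-yl]-3-chlorooxan-2-yl]ethan-1-ol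
Product: 22 2-[(2S,3S,5R,6R)-5-bromo-6-[(2E)-3-bromopent-2-en-1-yl]-3-chlorooxan-2-yl]acetaldehyde
Conditions: Dess–Martin periodinane, NaHCO3, CH2Cl2, 0 °C; used at once
Reagents that add atoms: none
Why: Dess–Martin oxidation gives the β-alkoxy aldehyde under neutral conditions that avoid β-elimination of the ring oxygen.

Step 18
Reactants: 22 2-[(2S,3S,5R,6R)-5-bromo-6-[(2E)-3-bromopent-2-en-1-yl]-3-chlorooxan-2-yl]acetaldehyde
Product: 23 {(3Z)-5-[(2S,3S,5R,6R)-5-bromo-6-[(2E)-3-bromopent-2-en-1-yl]-3-chlorooxan-2-yl]pent-3-en-1-yn-1-yl}tri(propan-2-yl)silane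
Conditions: i-Pr3SiC≡CCH2Si(i-Pr)3, n-BuLi, THF, −78 °C; then 22, −78 to 0 °C
Reagents that add atoms: 1,3-bis(triisopropylsilyl)propyne, CC(C)[Si](C(C)C)(C(C)C)C#CC[Si](C(C)C)(C(C)C)C(C)C
Why: Peterson olefination with the lithiated bis(silyl)propyne: the bulky triisopropylsilyl groups steer addition and silanolate elimination so that the Z enyne should predominate.

Step 19
Reactants: 23 {(3Z)-5-[(2S,3S,5R,6R)-5-bromo-6-[(2E)-3-bromopent-2-en-1-yl]-3-chlorooxan-2-yl]pent-3-en-1-yn-1-yl}tri(propan-2-yl)silane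
Product: 24 (2S,3S,5R,6R)-5-bromo-6-[(2E)-3-bromopent-2-en-1-yl]-3-chloro-2-[(2Z)-pent-2-en-4-yn-1-yl]oxane
Conditions: n-Bu4NF, THF, 0 °C
Reagents that add atoms: none
Why: Fluoride cleaves the alkynyl C–Si bond at low temperature to give the terminal alkyne, which is the target.

**Compound list**

1 | but-1-yne | C#CCC | starting material
2 | (E)-2-bromo-1-iodobut-1-ene | I/C=C(/Br)CC | intermediate
3 | methyl (2E)-3-bromopent-2-enoate | COC(=O)/C=C(/Br)CC | intermediate
4 | (2E)-3-bromopent-2-en-1-ol | OC/C=C(/Br)CC | intermediate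
5 | (2E)-3-bromo-1-iodopent-2-ene | IC/C=C(/Br)CC | intermediate
6 | 3-[(tert-butyldiphenylsilyl)oxy]propanal | CC(C)(C)[Si](c1ccccc1)(c1ccccc1)OCCC=O | starting material
7 | rac-5-[(tert-butyldiphenylsilyl)oxy]pent-1-en-3-ol | CC(C)(C)[Si](c1ccccc1)(c1ccccc1)OCCC(O)C=C | intermediate
8 | (3S)-5-[(tert-butyldiphenylsilyl)oxy]pent-1-en-3-ol | CC(C)(C)[Si](c1ccccc1)(c1ccccc1)OCC[C@@H](C=C)O | intermediate
9 | 2-{[(3S)-5-[(tert-butyldiphenylsilyl)oxy]pent-1-en-3-yl]oxy}acetic acid | CC(C)(C)[Si](c1ccccc1)(c1ccccc1)OCC[C@@H](C=C)OCC(=O)O | intermediate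
10 | (4S)-4-benzyl-1,3-oxazolidin-2-one | O=C1N[C@@H](Cc2ccccc2)CO1 | starting material
11 | mixed anhydride of acid 9 with pivalic acid (not isolated) | CC(C)(C)[Si](c1ccccc1)(c1ccccc1)OCC[C@@H](C=C)OCC(=O)OC(=O)C(C)(C)C | intermediate
12 | (4S)-4-benzyl-3-(2-{[(3S)-5-[(tert-butyldiphenylsilyl)oxy]pent-1-en-3-yl]oxy}acetyl)-1,3-oxazolidin-2-one | CC(C)(C)[Si](c1ccccc1)(c1ccccc1)OCC[C@@H](C=C)OCC(=O)N1C(=O)OC[C@@H]1Cc1ccccc1 | intermediate
13 | sodium (Z)-enolate of 12 (not isolated) | CC(C)(C)[Si](c1ccccc1)(c1ccccc1)OCC[C@@H](C=C)O/C=C(\[O-])N1C(=O)OC[C@@H]1Cc1ccccc1.[Na+] | intermediate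
14 | (4S)-4-benzyl-3-[(2R,4E)-5-bromo-2-{[(3S)-5-[(tert-butyldiphenylsilyl)oxy]pent-1-en-3-yl]oxy}hept-4-enoyl]-1,3-oxazolidin-2-one | CC(C)(C)[Si](c1ccccc1)(c1ccccc1)OCC[C@@H](C=C)O[C@H](C/C=C(/Br)CC)C(=O)N1C(=O)OC[C@@H]1Cc1ccccc1 | intermediate
15 | (2R,4E)-5-bromo-2-{[(3S)-5-[(tert-butyldiphenylsilyl)oxy]pent-1-en-3-yl]oxy}hept-4-en-1-ol | CC(C)(C)[Si](c1ccccc1)(c1ccccc1)OCC[C@@H](C=C)O[C@H](C/C=C(/Br)CC)CO | intermediate
16 | (2R,4E)-5-bromo-2-{[(3S)-5-[(tert-butyldiphenylsilyl)oxy]pent-1-en-3-yl]oxy}hept-4-enal | CC(C)(C)[Si](c1ccccc1)(c1ccccc1)OCC[C@@H](C=C)O[C@H](C/C=C(/Br)CC)C=O | intermediate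
17 | (2S,3S,5R,6R)-6-[(2E)-3-bromopent-2-en-1-yl]-2-{2-[(tert-butyldiphenylsilyl)oxy]ethyl}-3-chlorooxan-5-ol (all-cis) | CC(C)(C)[Si](c1ccccc1)(c1ccccc1)OCC[C@@H]1O[C@H](C/C=C(/Br)CC)[C@H](O)C[C@@H]1Cl | intermediate
18 | (2S,3S,5S,6R)-6-[(2E)-3-bromopent-2-en-1-yl]-2-{2-[(tert-butyldiphenylsilyl)oxy]ethyl}-3-chlorooxan-5-yl 4-nitrobenzoate | CC(C)(C)[Si](c1ccccc1)(c1ccccc1)OCC[C@@H]1O[C@H](C/C=C(/Br)CC)[C@@H](OC(=O)c2ccc(cc2)[N+](=O)[O-])C[C@@H]1Cl | intermediate
19 | (2S,3S,5S,6R)-6-[(2E)-3-bromopent-2-en-1-yl]-2-{2-[(tert-butyldiphenylsilyl)oxy]ethyl}-3-chlorooxan-5-ol | CC(C)(C)[Si](c1ccccc1)(c1ccccc1)OCC[C@@H]1O[C@H](C/C=C(/Br)CC)[C@@H](O)C[C@@H]1Cl | intermediate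
20 | (2S,3S,5R,6R)-5-bromo-6-[(2E)-3-bromopent-2-en-1-yl]-2-{2-[(tert-butyldiphenylsilyl)oxy]ethyl}-3-chlorooxane | CC(C)(C)[Si](c1ccccc1)(c1ccccc1)OCC[C@@H]1O[C@H](C/C=C(/Br)CC)[C@H](Br)C[C@@H]1Cl | intermediate
21 | 2-[(2S,3S,5R,6R)-5-bromo-6-[(2E)-3-bromopent-2-en-1-yl]-3-chlorooxan-2-yl]ethan-1-ol | OCC[C@@H]1O[C@H](C/C=C(/Br)CC)[C@H](Br)C[C@@H]1Cl | intermediate
22 | 2-[(2S,3S,5R,6R)-5-bromo-6-[(2E)-3-bromopent-2-en-1-yl]-3-chlorooxan-2-yl]acetaldehyde | O=CC[C@@H]1O[C@H](C/C=C(/Br)CC)[C@H](Br)C[C@@H]1Cl | intermediate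
23 | {(3Z)-5-[(2S,3S,5R,6R)-5-bromo-6-[(2E)-3-bromopent-2-en-1-yl]-3-chlorooxan-2-yl]pent-3-en-1-yn-1-yl}tri(propan-2-yl)silane | CC(C)[Si](C(C)C)(C(C)C)C#C/C=C\C[C@@H]1O[C@H](C/C=C(/Br)CC)[C@H](Br)C[C@@H]1Cl | intermediate
24 | (2S,3S,5R,6R)-5-bromo-6-[(2E)-3-bromopent-2-en-1-yl]-3-chloro-2-[(2Z)-pent-2-en-4-yn-1-yl]oxane | C#C/C=C\C[C@@H]1O[C@H](C/C=C(/Br)CC)[C@H](Br)C[C@@H]1Cl | target

**Count**

Total step count: 19. Longest linear sequence: 15 steps (steps 5 to 19, from 6); the iodide arm (steps 1 to 4) joins at step 9.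

**Steps most likely to fail**

1. Step 12 (key cyclisation). The olefin is deactivated by the neighbouring, titanium-bound ether oxygen and may add too slowly. Ionisation of the allylic C2–O1 bond, proton loss instead of chloride transfer, or external anti capture of chloride (equatorial chlorine at C3) could then take over. The fallback sets out from alcohol 15 and returns at alcohol 19, closing the same C4–C5 bond by an aldol addition. Tsuji–Wacker oxidation of the vinyl group of 15 (PdCl2, CuCl, O2, DMF/H2O) should give the hydroxy methyl ketone F1, and Dess–Martin oxidation the keto aldehyde F2. Amine-catalysed intramolecular aldol addition of the methyl ketone (enamine carbon C4) onto the aldehyde C5 ((S)-proline, DMSO, rt) should give the 5-hydroxy-oxan-3-one F3, with the C5 hydroxyl equatorial as the thermodynamically preferred aldol. Silylation (Et3SiOTf, 2,6-lutidine) gives the triethylsilyl ether F4. NaBH4 in MeOH at −40 °C (axial hydride attack) gives the equatorial C3 alcohol F5. Chlorination with inversion (CCl4, P(n-C8H17)3, toluene, 60 °C) gives the axial chloride F6. Selective removal of the triethylsilyl group (pyridinium 4-toluenesulfonate, MeOH, 0 °C) then gives 19. This costs three more steps and replaces steps 11 to 14.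

2. Step 13 (inversion at C5). E2 elimination of the axial oxyphosphonium group, which has anti-periplanar axial hydrogens on C4 and C6, may outrun substitution at this hindered carbinol. The fallback sets out from 17 and returns at 19 by sulfonate displacement instead of redox condensation. Triflation (Tf2O, pyridine, CH2Cl2, −20 °C) gives the axial triflate F7. Lattrell–Dax displacement with the weakly basic nitrite ion (KNO2, DMF, rt) gives the equatorial nitrite ester F8, which hydrolyses on aqueous work-up to 19.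

3. Step 15 (axial bromide at C5). The ring oxygen O1 is anti-periplanar to the equatorial leaving group and may participate at 60 °C, leading to ring contraction or substitution with retention, while axial attack of bromide past the syn-axial chlorine is slow. The fallback sets out from 19 and returns at 20, separating activation from displacement. Sulfonylation (ClCH2SO2Cl, 2,6-lutidine, CH2Cl2, 0 °C) gives the isolated chloromethanesulfonate F9. This is then displaced with inversion by an excess of a soluble bromide salt at lower temperature (LiBr, DMF, 40 °C) to give 20.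

**Further compounds**

F1 | step 12 | (3S)-3-{[(2R,4E)-5-bromo-1-hydroxyhept-4-en-2-yl]oxy}-5-[(tert-butyldiphenylsilyl)oxy]pentan-2-one | CC(C)(C)[Si](c1ccccc1)(c1ccccc1)OCC[C@@H](C(C)=O)O[C@H](C/C=C(/Br)CC)CO
F2 | step 12 | (2R,4E)-5-bromo-2-{[(3S)-5-[(tert-butyldiphenylsilyl)oxy]-2-oxopentan-3-yl]oxy}hept-4-enal | CC(C)(C)[Si](c1ccccc1)(c1ccccc1)OCC[C@@H](C(C)=O)O[C@H](C/C=C(/Br)CC)C=O
F3 | step 12 | (2S,5S,6R)-6-[(2E)-3-bromopent-2-en-1-yl]-2-{2-[(tert-butyldiphenylsilyl)oxy]ethyl}-5-hydroxyoxan-3-one | CC(C)(C)[Si](c1ccccc1)(c1ccccc1)OCC[C@@H]1O[C@H](C/C=C(/Br)CC)[C@@H](O)CC1=O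
F4 | step 12 | (2S,5S,6R)-6-[(2E)-3-bromopent-2-en-1-yl]-2-{2-[(tert-butyldiphenylsilyl)oxy]ethyl}-5-[(triethylsilyl)oxy]oxan-3-one | CC(C)(C)[Si](c1ccccc1)(c1ccccc1)OCC[C@@H]1O[C@H](C/C=C(/Br)CC)[C@@H](O[Si](CC)(CC)CC)CC1=O
F5 | step 12 | (2S,3R,5S,6R)-6-[(2E)-3-bromopent-2-en-1-yl]-2-{2-[(tert-butyldiphenylsilyl)oxy]ethyl}-5-[(triethylsilyl)oxy]oxan-3-ol | CC(C)(C)[Si](c1ccccc1)(c1ccccc1)OCC[C@@H]1O[C@H](C/C=C(/Br)CC)[C@@H](O[Si](CC)(CC)CC)C[C@H]1O
F6 | step 12 | (2S,3S,5S,6R)-6-[(2E)-3-bromopent-2-en-1-yl]-2-{2-[(tert-butyldiphenylsilyl)oxy]ethyl}-3-chloro-5-[(triethylsilyl)oxy]oxane | CC(C)(C)[Si](c1ccccc1)(c1ccccc1)OCC[C@@H]1O[C@H](C/C=C(/Br)CC)[C@@H](O[Si](CC)(CC)CC)C[C@@H]1Cl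
F7 | step 13 | (2S,3S,5R,6R)-6-[(2E)-3-bromopent-2-en-1-yl]-2-{2-[(tert-butyldiphenylsilyl)oxy]ethyl}-3-chlorooxan-5-yl trifluoromethanesulfonate | CC(C)(C)[Si](c1ccccc1)(c1ccccc1)OCC[C@@H]1O[C@H](C/C=C(/Br)CC)[C@H](OS(=O)(=O)C(F)(F)F)C[C@@H]1Cl
F8 | step 13 | (2S,3S,5S,6R)-6-[(2E)-3-bromopent-2-en-1-yl]-2-{2-[(tert-butyldiphenylsilyl)oxy]ethyl}-3-chlorooxan-5-yl nitrite | CC(C)(C)[Si](c1ccccc1)(c1ccccc1)OCC[C@@H]1O[C@H](C/C=C(/Br)CC)[C@@H](ON=O)C[C@@H]1Cl
F9 | step 15 | (2S,3S,5S,6R)-6-[(2E)-3-bromopent-2-en-1-yl]-2-{2-[(tert-butyldiphenylsilyl)oxy]ethyl}-3-chlorooxan-5-yl chloromethanesulfonate | CC(C)(C)[Si](c1ccccc1)(c1ccccc1)OCC[C@@H]1O[C@H](C/C=C(/Br)CC)[C@@H](OS(=O)(=O)CCl)C[C@@H]1Cl
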